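**Assumption:** the target SMILES has no stereocentre and no configurationally stable axis, so the compound is achiral and no stereocontrol is needed.

## Retrosynthetic overview

1. Target ⇐ its O-mesylate ⇐ double hydrodediazoniation of a bis-aniline. An NH2 at C4 of each ring directs the four bromines to C3/C5 of both rings and is then replaced by H.
2. Bis-aniline ⇐ dinitro diaryl ether. The ring-B C6–Br comes from OH-directed bromination of the p-nitrophenol, and the ring-B nitrogen from para-nitrosation/oxidation of a 2-aryloxyphenol.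
3. Diaryl ether C–O bond ⇐ SNAr of catechol on 1-fluoro-2-methoxy-4-nitrobenzene (ring A is bought as an arene).
4. Catechol (ring B) ⇐ cyclohexane-1,2-dione ⇐ diketo diester ⇐ crossed Claisen C–C bond formation between diethyl oxalate and diethyl adipate, then Dieckmann closure.
5. Ring order: the ring-B carbocycle is built first (Claisen/Dieckmann) and then aromatised; ring A is attached intact.

## Route

Step 1
Reactants: 1 diethyl adipate; 2 diethyl oxalate
Product: 4 diethyl 2,3-dioxocyclohexane-1,4-dicarboxylate (bis-enol tautomer), via oxalyl-adipate triester 3 (not isolated)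
Conditions: NaOEt (2.2 equiv), EtOH/Et2O, 0 °C → reflux, EtOH distilled off; then cold aq. HCl
Reagents that add atoms: none
Why: Crossed Claisen condensation in which non-enolisable, highly electrophilic diethyl oxalate is the only acceptor for the adipate enolate (this intermolecular C–C bond becomes a C(O)–C bond of ring B), followed by Dieckmann cyclisation onto the second oxalyl carbonyl and driven by the stable bis-enolate; no stereocentre survives because the product is fully enolised.

Step 2
Reactants: 4 diethyl 2,3-dioxocyclohexane-1,4-dicarboxylate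
Product: 5 cyclohexane-1,2-dione
Conditions: 10% aq. H2SO4, reflux, 4 h; continuous Et2O extraction, distillation
Reagents that add atoms: none
Why: Acid hydrolysis of both β-keto esters and decarboxylation of the resulting β-keto acids through the usual cyclic six-membered transition state.

Step 3
Reactants: 5 cyclohexane-1,2-dione
Product: 6 catechol (benzene-1,2-diol)
Conditions: 10% Pd/C (5 mol %), p-cymene, reflux (177 °C), N2 sweep
Reagents that add atoms: none
Why: Pd-catalysed acceptorless dehydrogenation of the diosphenol (enol form of 5) removes one H2, and tautomerisation to the aromatic catechol makes the dehydrogenative aromatisation irreversible.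

Step 4
Reactants: 6 catechol (3 equiv); 7 1-fluoro-2-methoxy-4-nitrobenzene (commercial 2-fluoro-5-nitroanisole)
Product: 8 2-(2-methoxy-4-nitrophenoxy)phenol
Conditions: K2CO3 (1.5 equiv), DMF, 80 °C, N2
Reagents that add atoms: none
Why: SNAr displacement of the fluoride para to the nitro group by catecholate, kept at mono-arylation by the excess of catechol (any Smiles rearrangement of the product phenoxide is degenerate because ring B is still symmetric).

Step 5
Reactants: 8 2-(2-methoxy-4-nitrophenoxy)phenol
Product: 9 2-(2-methoxy-4-nitrophenoxy)-4-nitrosophenol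
Conditions: NaNO2 (1.1 equiv), H2SO4 (1.1 equiv), AcOH/H2O, 0–5 °C; product filtered off
Reagents that add atoms: sodium nitrite [Na+].[O-]N=O
Why: Electrophilic C-nitrosation by NO+ is highly para-selective for phenols, and the position para to the OH of ring B is the only strongly activated site because ring A is nitro-deactivated.

Step 6
Reactants: 9 2-(2-methoxy-4-nitrophenoxy)-4-nitrosophenol
Product: 10 2-(2-methoxy-4-nitrophenoxy)-4-nitrophenol
Conditions: 30% aq. HNO3 (1.5 equiv), AcOH, 20–30 °C
Reagents that add atoms: nitric acid O[N+](=O)[O-]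
Why: Oxidation of the p-nitrosophenol (quinone monooxime tautomer) to the p-nitrophenol by dilute nitric acid, mild enough to avoid a second ring nitration.

Step 7
Reactants: 10 2-(2-methoxy-4-nitrophenoxy)-4-nitrophenol
Product: 11 2-bromo-6-(2-methoxy-4-nitrophenoxy)-4-nitrophenol
Conditions: Br2 (1.05 equiv), AcOH, rt → 40 °C
Reagents that add atoms: bromine BrBr
Why: Electrophilic aromatic bromination goes to the only free position ortho to the phenolic OH (para is blocked by NO2, the other ortho by the aryloxy group), while the nitro-deactivated anisole ring A does not react.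

Step 8
Reactants: 11 2-bromo-6-(2-methoxy-4-nitrophenoxy)-4-nitrophenol
Product: 12 2-bromo-6-(2-methoxy-4-nitrophenoxy)-4-nitrophenyl methanesulfonate
Conditions: MsCl (1.3 equiv), Et3N (1.6 equiv), DMAP (cat.), CH2Cl2, 0 °C
Reagents that add atoms: methanesulfonyl chloride CS(=O)(=O)Cl
Why: O-sulfonylation masks the phenol with a group that survives Fe/AcOH, NBS and strong acid and prevents quinone-imine oxidation of the later aminophenol; at 0 °C the phenoxide is trapped before any Smiles migration, and the phenoxide para to NO2 is in any case the favoured isomer.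

Step 9
Reactants: 12 2-bromo-6-(2-methoxy-4-nitrophenoxy)-4-nitrophenyl methanesulfonate
Product: 13 4-amino-2-(4-amino-2-methoxyphenoxy)-6-bromophenyl methanesulfonate
Conditions: Fe powder (10 equiv), AcOH/EtOH/H2O, 70 °C
Reagents that add atoms: none
Why: Béchamp-type dissolving-metal reduction converts both nitro groups to anilines without touching the aryl bromide, the aryl mesylate or the ethers.

Step 10
Reactants: 13 4-amino-2-(4-amino-2-methoxyphenoxy)-6-bromophenyl methanesulfonate
Product: 14 4-amino-6-(4-amino-3,5-dibromo-2-methoxyphenoxy)-2,3,5-tribromophenyl methanesulfonate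
Conditions: NBS (4.1 equiv), MeCN, 0 °C → rt, dark
Reagents that add atoms: N-bromosuccinimide O=C1CCC(=O)N1Br
Why: Electrophilic aromatic bromination in which each NH2 (para position blocked) directs to both of its ortho positions, reinforced by OMe on ring A and by the bridging oxygen on ring B, placing Br at C3 and C5 of both rings.

Step 11
Reactants: 14 4-amino-6-(4-amino-3,5-dibromo-2-methoxyphenoxy)-2,3,5-tribromophenyl methanesulfonate
Product: 16 2,3,5-tribromo-6-(3,5-dibromo-2-methoxyphenoxy)phenyl methanesulfonate, via bis-diazonium salt 15 (not isolated)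
Conditions: NaNO2 (2.6 equiv), conc. H2SO4/AcOH, 0–10 °C; then 50% aq. H3PO2 (20 equiv), Cu2O (cat.), 0 °C → rt
Reagents that add atoms: none
Why: Diazotisation with nitrosylsulfuric acid (needed for the weakly basic 2,6-dibromoanilines, and chloride-free to avoid halogen exchange) followed by radical-chain hydrodediazoniation with hypophosphorous acid replaces both NH2 groups by H.

Step 12
Reactants: 16 2,3,5-tribromo-6-(3,5-dibromo-2-methoxyphenoxy)phenyl methanesulfonate
Product: 17 2,3,5-tribromo-6-(3,5-dibromo-2-methoxyphenoxy)phenol (target)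
Conditions: KOH (4 equiv), MeOH/THF/H2O, 50 °C; then aq. HCl
Reagents that add atoms: none
Why: Basic cleavage of the aryl sulfonate ester is easy because the tribromophenoxide is a good leaving group, while the unactivated aryl bromides, the methyl ether and the diaryl ether are inert (ring A has no activating group, so no Smiles rearrangement).

## Compound list

1 | diethyl adipate | CCOC(=O)CCCCC(=O)OCC | starting material
2 | diethyl oxalate | CCOC(=O)C(=O)OCC | starting material
3 | diethyl 3-(ethoxycarbonyl)-2-oxoheptanedioate (oxalyl-adipate triester, present as its sodium enolate; enolisable CH, no defined stereocentre) | CCOC(=O)C(=O)C(C(=O)OCC)CCCC(=O)OCC | intermediate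
4 | diethyl 2,3-dioxocyclohexane-1,4-dicarboxylate, drawn as its bis-enol diethyl 2,3-dihydroxycyclohexa-1,3-diene-1,4-dicarboxylate | CCOC(=O)C1=C(O)C(O)=C(C(=O)OCC)CC1 | intermediate
5 | cyclohexane-1,2-dione | O=C1CCCCC1=O | intermediate
6 | catechol (benzene-1,2-diol) | Oc1ccccc1O | intermediate
7 | 1-fluoro-2-methoxy-4-nitrobenzene | COc1cc([N+](=O)[O-])ccc1F | starting material
8 | 2-(2-methoxy-4-nitrophenoxy)phenol | COc1cc([N+](=O)[O-])ccc1Oc1ccccc1O | intermediate
9 | 2-(2-methoxy-4-nitrophenoxy)-4-nitrosophenol | COc1cc([N+](=O)[O-])ccc1Oc1cc(N=O)ccc1O | intermediate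
10 | 2-(2-methoxy-4-nitrophenoxy)-4-nitrophenol | COc1cc([N+](=O)[O-])ccc1Oc1cc([N+](=O)[O-])ccc1O | intermediate
11 | 2-bromo-6-(2-methoxy-4-nitrophenoxy)-4-nitrophenol | COc1cc([N+](=O)[O-])ccc1Oc1cc([N+](=O)[O-])cc(Br)c1O | intermediate
12 | 2-bromo-6-(2-methoxy-4-nitrophenoxy)-4-nitrophenyl methanesulfonate | COc1cc([N+](=O)[O-])ccc1Oc1cc([N+](=O)[O-])cc(Br)c1OS(C)(=O)=O | intermediate
13 | 4-amino-2-(4-amino-2-methoxyphenoxy)-6-bromophenyl methanesulfonate | COc1cc(N)ccc1Oc1cc(N)cc(Br)c1OS(C)(=O)=O | intermediate
14 | 4-amino-6-(4-amino-3,5-dibromo-2-methoxyphenoxy)-2,3,5-tribromophenyl methanesulfonate | COc1c(Br)c(N)c(Br)cc1Oc1c(Br)c(N)c(Br)c(Br)c1OS(C)(=O)=O | intermediate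
15 | bis-diazonium salt: 2,3,5-tribromo-6-(3,5-dibromo-4-diazonio-2-methoxyphenoxy)-4-diazoniophenyl methanesulfonate bis(hydrogen sulfate) | COc1c(Br)c([N+]#N)c(Br)cc1Oc1c(Br)c([N+]#N)c(Br)c(Br)c1OS(C)(=O)=O.OS(=O)(=O)[O-].OS(=O)(=O)[O-] | intermediate
16 | 2,3,5-tribromo-6-(3,5-dibromo-2-methoxyphenoxy)phenyl methanesulfonate | COc1c(Br)cc(Br)cc1Oc1c(Br)cc(Br)c(Br)c1OS(C)(=O)=O | intermediate
17 | 2,3,5-tribromo-6-(3,5-dibromo-2-methoxyphenoxy)phenol | COc1c(Br)cc(Br)cc1Oc1c(Br)cc(Br)c(Br)c1O | target

## Count and risks

Total step count: 12. Longest linear sequence: 12 steps (1/2 → 17; compound 7 enters at step 4).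

Steps most likely to fail:

Step 3 (dehydrogenation of 5 to catechol; 5 is volatile and prone to self-condensation at the temperature needed). The fallback sets out from 4 and comes back at 6, aromatising before the esters are removed. Compound 4 is treated with Br2 (1.0 equiv, CHCl3, 0 °C → reflux; α-bromination then loss of HBr) to give diethyl 2,3-dihydroxyterephthalate F1. This is saponified (aq. NaOH, reflux under N2, then HCl) to 2,3-dihydroxyterephthalic acid F2. Both salicylic-type carboxyl groups are then removed thermally (Cu powder, quinoline, 210 °C) to give catechol 6.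

Step 5 (para-nitrosation of 8, with the follow-up oxidation of step 6 at risk of over-nitration). The fallback sets out from 8 and comes back at 13, bringing in the ring-B nitrogen by azo coupling instead. The phenoxide of 8 (aq. NaOH/EtOH, 0–5 °C) is coupled with commercial benzenediazonium tetrafluoroborate, which attacks para to the oxygen and gives 2-(2-methoxy-4-nitrophenoxy)-4-[(E)-phenyldiazenyl]phenol F3. Bromination ortho to the OH (Br2, AcOH) gives 2-bromo-6-(2-methoxy-4-nitrophenoxy)-4-[(E)-phenyldiazenyl]phenol F4. Mesylation (MsCl, Et3N, CH2Cl2, 0 °C) gives 2-bromo-6-(2-methoxy-4-nitrophenoxy)-4-[(E)-phenyldiazenyl]phenyl methanesulfonate F5. Reduction with SnCl2·2H2O in conc. HCl/EtOH at 70 °C reduces the nitro group and cleaves the azo link in one operation, giving 13 after removal of the co-formed aniline.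

Step 11 (double hydrodediazoniation of two hindered, weakly basic anilines). The fallback sets out from 14 and comes back at 16, replacing direct reduction by iodide capture and selective de-iodination. Compound 14 is diazotised as before to 15, which is quenched with aqueous KI (0 °C → rt) to give 2,3,5-tribromo-6-(3,5-dibromo-4-iodo-2-methoxyphenoxy)-4-iodophenyl methanesulfonate F6. Treatment with i-PrMgCl·LiCl (2.2 equiv, THF, −40 °C) exchanges only the two iodines (I/Mg exchange is far faster than Br/Mg, and the 2,6-dibromoaryl Grignard is stable at this temperature). A MeOH quench then gives 16.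

## Further compounds

F1 | step 3 | diethyl 2,3-dihydroxyterephthalate | CCOC(=O)c1ccc(C(=O)OCC)c(O)c1O
F2 | step 3 | 2,3-dihydroxyterephthalic acid | OC(=O)c1ccc(C(=O)O)c(O)c1O
F3 | step 5 | 2-(2-methoxy-4-nitrophenoxy)-4-[(E)-phenyldiazenyl]phenol | COc1cc([N+](=O)[O-])ccc1Oc1cc(/N=N/c2ccccc2)ccc1O
F4 | step 5 | 2-bromo-6-(2-methoxy-4-nitrophenoxy)-4-[(E)-phenyldiazenyl]phenol | COc1cc([N+](=O)[O-])ccc1Oc1cc(/N=N/c2ccccc2)cc(Br)c1O
F5 | step 5 | 2-bromo-6-(2-methoxy-4-nitrophenoxy)-4-[(E)-phenyldiazenyl]phenyl methanesulfonate | COc1cc([N+](=O)[O-])ccc1Oc1cc(/N=N/c2ccccc2)cc(Br)c1OS(C)(=O)=O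
F6 | step 11 | 2,3,5-tribromo-6-(3,5-dibromo-4-iodo-2-methoxyphenoxy)-4-iodophenyl methanesulfonate | COc1c(Br)c(I)c(Br)cc1Oc1c(Br)c(I)c(Br)c(Br)c1OS(C)(=O)=O
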